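**Plan**

- Working numbering: C1 (ring-fusion CMe), C2=C3, C4 (C(OH)iPr), C5 (ring-fusion CH), C6 (CH–O–vanilloyl), C7, C8 (C(OH)Me), C9, C10. The five-membered ring is C1–C5 and the seven-membered ring is C1, C5–C10. In the azulene names C3, C3a, C4, C6, C8a correspond to C4, C5, C6, C8, C1.
- Enabling feature: the cyclopentenol ring is a masked cyclopent-2-enone (C4=O beside C2=C3) whose C5–C1 edge lies in the seven-membered ring, so C1–C2 can come from a cross-conjugated dienone C2=C3–C4(=O)–C5=C1 by 4π closure at the methyl-bearing C1.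
- Cuts, in retrosynthetic order: C6–O ester bond (with inversion), C4–isopropyl, C1–C2 (Nazarov), C4–C5 (alkenyllithium plus silylacrolein), the C6 carbinol C–H, the C1–O ether bridge, and the two C–C bonds of a furan/oxyallyl (4+3) adduct.
- Forward: the seven-membered ring is made first from 2,5-dimethylfuran and tetrabromoacetone, desymmetrised and opened to a cycloheptenone. The silylpropenoyl arm is attached at C5, the five-membered ring closes by a silicon-directed Nazarov reaction, and the isopropyl and vanilloyl groups follow.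
- Stereochemistry: C8 from enantioselective deprotonation of a meso ketone. C6 is first set cis to the C8 oxygen by oxazaborolidine reduction so that an acetonide bridges both oxygens, then inverted during esterification. C1 and C5 come from the Nazarov step under control of that bridge, and C4 from addition anti to the angular methyl.

Key step: step 12

Assumption: the (S,S)-lithium amide is taken to remove the proton that leads to enol ether 7 as drawn, and the (S)-oxazaborolidine to deliver hydride as in the usual model with the bromoalkenyl carbon as the large group; if either sense is the reverse, the enantiomeric reagent is used.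

**Step 1**
Reactants: 1 2,5-dimethylfuran; 2 1,1,3,3-tetrabromoacetone
Product: 4 (1R,5S)-1,5-dimethyl-8-oxabicyclo[3.2.1]oct-6-en-3-one (meso), via dibromo cycloadduct 3 (not isolated)
Conditions: Zn, B(OEt)3, THF, rt; then Zn–Cu couple, NH4Cl, MeOH, rt
Reagents that add atoms: none
Why: (4+3) cycloaddition of the zinc oxyallyl cation from the tetrabromoketone with the furan builds the oxygen-bridged seven-membered ring, and zinc–copper reduction removes both α-bromines; the cis bridge is enforced, so the product is a single meso compound.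

**Step 2**
Reactants: 4 (1R,5S)-1,5-dimethyl-8-oxabicyclo[3.2.1]oct-6-en-3-one
Product: 5 (1R,5S)-1,5-dimethyl-8-oxabicyclo[3.2.1]octan-3-one (meso)
Conditions: H2 (1 atm), 10% Pd/C, EtOAc, rt
Reagents that add atoms: none
Why: heterogeneous hydrogenation of the strained disubstituted alkene should be fast and leaves ketone, ether bridge and meso symmetry untouched.

**Step 3**
Reactants: 5 (1R,5S)-1,5-dimethyl-8-oxabicyclo[3.2.1]octan-3-one
Product: 7 (1S,5R)-1,5-dimethyl-3-(trimethylsilyloxy)-8-oxabicyclo[3.2.1]oct-2-ene, via lithium enolate 6 (not isolated)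
Conditions: lithium (S,S)-bis(1-phenylethyl)amide (from the amine and n-BuLi), Me3SiCl (internal quench), THF, −100 °C
Reagents that add atoms: chlorotrimethylsilane, C[Si](C)(C)Cl
Why: enantiotopic-group-selective deprotonation of a meso 8-oxabicyclo[3.2.1]octan-3-one by a chiral lithium amide with internal silyl quench is a known desymmetrisation; it decides which bridgehead becomes C1 and so fixes C8 as (R).

**Step 4**
Reactants: 7 (1S,5R)-1,5-dimethyl-3-(trimethylsilyloxy)-8-oxabicyclo[3.2.1]oct-2-ene
Product: 8 (R)-3,6-dimethyl-6-(trimethylsilyloxy)cyclohept-2-en-1-one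
Conditions: Me3SiOSO2CF3 (5 mol %), CH2Cl2, −78 → −20 °C; then Et3N
Reagents that add atoms: none
Why: Lewis-acid-triggered β-elimination (retro-oxa-Michael opening): silylation of the bridging oxygen, cleavage of the C1–O bond at the tertiary bridgehead with push from the enol ether, and silyl transfer to the departing oxygen give the enone with its tertiary silyl ether in place and C8 untouched.

**Step 5**
Reactants: 8 (R)-3,6-dimethyl-6-(trimethylsilyloxy)cyclohept-2-en-1-one
Product: 10 (R)-2-bromo-3,6-dimethyl-6-(trimethylsilyloxy)cyclohept-2-en-1-one, via dibromo ketone 9 (not isolated)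
Conditions: Br2, CH2Cl2, 0 °C; then Et3N, 0 °C → rt
Reagents that add atoms: bromine, BrBr
Why: α-bromination of an enone by addition–elimination: bromine adds across C5=C1 and the amine removes the acidic C5 proton with E1cB loss of the tertiary bromide, as for 3-methylcycloalkenones.

**Step 6**
Reactants: 10 (R)-2-bromo-3,6-dimethyl-6-(trimethylsilyloxy)cyclohept-2-en-1-one
Product: 11 (1R,6R)-2-bromo-3,6-dimethyl-6-(trimethylsilyloxy)cyclohept-2-en-1-ol
Conditions: (S)-1-methyl-3,3-diphenyl-tetrahydro-1H,3H-pyrrolo[1,2-c][1,3,2]oxazaborole (20 mol %), BH3·SMe2, THF, −20 °C; then MeOH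
Reagents that add atoms: none
Why: Corey–Bakshi–Shibata reduction, for which 2-bromoenones are good substrates; with the bromoalkenyl carbon as the large group the catalyst should deliver hydride to the face that gives the (1R) carbinol, with the new C6 oxygen cis to the C8 silyloxy group.

**Step 7**
Reactants: 11 (1R,6R)-2-bromo-3,6-dimethyl-6-(trimethylsilyloxy)cyclohept-2-en-1-ol
Product: 13 (1R,6R)-2-bromo-3,6,8,8-tetramethyl-7,9-dioxabicyclo[4.3.1]dec-2-ene, via bromo diol 12 (not isolated)
Conditions: pyridinium p-toluenesulfonate (10 mol %), MeOH, rt; evaporate; then 2-methoxypropene, same acid, CH2Cl2, 0 °C → rt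
Reagents that add atoms: 2-methoxypropene, COC(C)=C
Why: acid-catalysed methanolysis of the tertiary trimethylsilyl ether followed by acetonide formation; only the cis-1,3-diol can be bridged, so any trans isomer from step 6 is left behind as diol.

**Step 8**
Reactants: 14 3-(trimethylsilyl)prop-2-yn-1-ol
Product: 15 (E)-3-(trimethylsilyl)prop-2-en-1-ol
Conditions: NaAlH2(OCH2CH2OMe)2, Et2O, 0 °C → rt; aq. Rochelle salt
Reagents that add atoms: none
Why: alkoxide-directed trans-hydroalumination of a propargylic alcohol gives the E-alkene after protonolysis.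

**Step 9**
Reactants: 15 (E)-3-(trimethylsilyl)prop-2-en-1-ol
Product: 16 (E)-3-(trimethylsilyl)prop-2-enal
Conditions: MnO2 (activated), CH2Cl2, rt
Reagents that add atoms: none
Why: selective allylic oxidation by MnO2 without isomerisation of the vinylsilane; the volatile aldehyde is used as a solution.

**Step 10**
Reactants: 13 (1R,6R)-2-bromo-3,6,8,8-tetramethyl-7,9-dioxabicyclo[4.3.1]dec-2-ene; 16 (E)-3-(trimethylsilyl)prop-2-enal
Product: 18 (E)-1-[(1R,6R)-3,6,8,8-tetramethyl-7,9-dioxabicyclo[4.3.1]dec-2-en-2-yl]-3-(trimethylsilyl)prop-2-en-1-ol (both carbinol epimers), via alkenyllithium 17 (not isolated)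
Conditions: t-BuLi (2.1 equiv), Et2O, −78 °C; then 16, −78 → −40 °C; aq. NH4Cl
Reagents that add atoms: none
Why: bromine–lithium exchange gives an alkenyllithium that cannot lose the C6 oxygen (that would need a seven-membered cyclic allene) and adds 1,2 to the enal to form C4–C5; the carbinol configuration is irrelevant because it is oxidised next.

**Step 11**
Reactants: 18 (E)-1-[(1R,6R)-3,6,8,8-tetramethyl-7,9-dioxabicyclo[4.3.1]dec-2-en-2-yl]-3-(trimethylsilyl)prop-2-en-1-ol
Product: 19 (E)-1-[(1R,6R)-3,6,8,8-tetramethyl-7,9-dioxabicyclo[4.3.1]dec-2-en-2-yl]-3-(trimethylsilyl)prop-2-en-1-one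
Conditions: Dess–Martin periodinane, NaHCO3, CH2Cl2, 0 °C → rt
Reagents that add atoms: none
Why: buffered Dess–Martin oxidation of a bis-allylic alcohol gives the cross-conjugated dienone without touching the acetonide or the vinylsilane.

**Step 12 (key step)**
Reactants: 19 (E)-1-[(1R,6R)-3,6,8,8-tetramethyl-7,9-dioxabicyclo[4.3.1]dec-2-en-2-yl]-3-(trimethylsilyl)prop-2-en-1-one
Product: 21 (3aS,4R,6R,8aS)-6,8a-dimethyl-4,6-(propane-2,2-diyldioxy)-4,5,6,7,8,8a-hexahydroazulen-3(3aH)-one, via iron dienolate 20 (not isolated)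
Conditions: FeCl3 (1.1 equiv), 2,6-di-tert-butylpyridine (0.2 equiv), CH2Cl2, −40 → 0 °C; then cold aq. NaHCO3
Reagents that add atoms: none
Why: FeCl3 binds the ketone and generates a 3-oxidopentadienyl cation that closes between C1 and C2; the oxyallyl cation so formed is stabilised by the β C–Si bond and loses the silyl group as Me3SiCl, which places the alkene at C2=C3 only, and dienolate 20 is protonated at C5 on quench. The closest known reaction type is the silicon-directed Nazarov cyclisation of β-silylvinyl cycloalkenyl ketones, used here with a fully substituted ring terminus. The five-membered ring closes by thermal conrotatory 4π electrocyclisation forming C1–C2. C1 is set by torquoselectivity: the dioxane bridge covers the lower face of the seven-membered ring, so C2 should bond to C1 from the upper face and the small methyl group, not the new ring, turns into the pocket under the ring. C5 is set by kinetic protonation of 20 from the upper face, anti to the adjacent angular methyl and the axial C6 oxygen, which gives the trans ring fusion. The step needs regiocontrol of the alkene (secured by silicon), facial control (secured by the bridge) and survival of the acetonide and the C6–O bond (the hindered pyridine removes HCl and the cold basic quench limits β-elimination from 20).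

**Step 13**
Reactants: 21 (3aS,4R,6R,8aS)-6,8a-dimethyl-4,6-(propane-2,2-diyldioxy)-4,5,6,7,8,8a-hexahydroazulen-3(3aH)-one
Product: 22 (3S,3aS,4R,6R,8aS)-6,8a-dimethyl-3-(propan-2-yl)-4,6-(propane-2,2-diyldioxy)-3,3a,4,5,6,7,8,8a-octahydroazulen-3-ol
Conditions: i-PrMgCl, CeCl3 (dried), THF, −78 °C; then 21, −78 °C; aq. NH4Cl
Reagents that add atoms: isopropylmagnesium chloride, CC(C)[Mg]Cl (used as isopropylcerium dichloride, CC(C)[Ce](Cl)Cl)
Why: organocerium 1,2-addition to an enolisable enone, the low basicity suppressing enolisation, β-elimination of the C6 oxygen and conjugate addition; the lower face of C4 is shielded by the axial angular methyl and the C6 oxygen, so isopropyl should enter from above and leave the hydroxyl cis to the C1 methyl.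

**Step 14**
Reactants: 22 (3S,3aS,4R,6R,8aS)-6,8a-dimethyl-3-(propan-2-yl)-4,6-(propane-2,2-diyldioxy)-3,3a,4,5,6,7,8,8a-octahydroazulen-3-ol
Product: 23 (3S,3aS,4R,6R,8aS)-6,8a-dimethyl-3-(propan-2-yl)-3,3a,4,5,6,7,8,8a-octahydroazulene-3,4,6-triol
Conditions: pyridinium p-toluenesulfonate (20 mol %), MeOH, 0 °C → rt
Reagents that add atoms: none
Why: acid-catalysed transketalisation; the strained bridged dioxane should cleave under acid weak enough to leave the tertiary allylic carbinol un-ionised.

**Step 15**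
Reactants: 24 vanillic acid
Product: 25 4-acetoxy-3-methoxybenzoic acid
Conditions: Ac2O, aq. NaOH, 0 °C; then HCl to pH 2
Reagents that add atoms: acetic anhydride, CC(=O)OC(C)=O
Why: Schotten–Baumann acetylation of the phenoxide; any mixed anhydride at the carboxyl group hydrolyses on acidification.

**Step 16**
Reactants: 23 (3S,3aS,4R,6R,8aS)-6,8a-dimethyl-3-(propan-2-yl)-3,3a,4,5,6,7,8,8a-octahydroazulene-3,4,6-triol; 25 4-acetoxy-3-methoxybenzoic acid
Product: 26 (3S,3aS,4S,6R,8aS)-3,6-dihydroxy-6,8a-dimethyl-3-(propan-2-yl)-3,3a,4,5,6,7,8,8a-octahydroazulen-4-yl 4-acetoxy-3-methoxybenzoate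
Conditions: PPh3, diisopropyl azodicarboxylate, toluene, 0 °C → rt
Reagents that add atoms: none
Why: Mitsunobu esterification: only the secondary C6 hydroxyl forms the alkoxyphosphonium ion (the two tertiary hydroxyls do not), and SN2 attack by the carboxylate inverts C6 to the target configuration.

**Step 17**
Reactants: 26 (3S,3aS,4S,6R,8aS)-3,6-dihydroxy-6,8a-dimethyl-3-(propan-2-yl)-3,3a,4,5,6,7,8,8a-octahydroazulen-4-yl 4-acetoxy-3-methoxybenzoate
Product: 27 (3S,3aS,4S,6R,8aS)-3,6-dihydroxy-6,8a-dimethyl-3-(propan-2-yl)-3,3a,4,5,6,7,8,8a-octahydroazulen-4-yl 4-hydroxy-3-methoxybenzoate (CNP0113302.1)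
Conditions: K2CO3 (0.2 equiv), MeOH, 0 °C
Reagents that add atoms: none
Why: base-catalysed methanolysis of the aryl acetate is much faster than that of the hindered, electron-rich secondary benzoate, so the phenol is freed without loss of the C6 ester.

**Compound list**

1 | 2,5-dimethylfuran | Cc1ccc(C)o1 | starting material
2 | 1,1,3,3-tetrabromopropan-2-one (1,1,3,3-tetrabromoacetone) | BrC(Br)C(=O)C(Br)Br | starting material
3 | 2,4-dibromo-1,5-dimethyl-8-oxabicyclo[3.2.1]oct-6-en-3-one (cis-bridged, C–Br epimers) | C[C@]12C=C[C@](C)(C(Br)C(=O)C1Br)O2 | intermediate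
4 | (1R,5S)-1,5-dimethyl-8-oxabicyclo[3.2.1]oct-6-en-3-one (meso) | C[C@]12C=C[C@](C)(CC(=O)C1)O2 | intermediate
5 | (1R,5S)-1,5-dimethyl-8-oxabicyclo[3.2.1]octan-3-one (meso) | C[C@]12CC[C@](C)(CC(=O)C1)O2 | intermediate
6 | lithium (1S,5R)-1,5-dimethyl-8-oxabicyclo[3.2.1]oct-2-en-3-olate | [Li]OC1=C[C@]2(C)CC[C@](C)(C1)O2 | intermediate
7 | (1S,5R)-1,5-dimethyl-3-(trimethylsilyloxy)-8-oxabicyclo[3.2.1]oct-2-ene | C[Si](C)(C)OC1=C[C@]2(C)CC[C@](C)(C1)O2 | intermediate
8 | (R)-3,6-dimethyl-6-(trimethylsilyloxy)cyclohept-2-en-1-one | CC1=CC(=O)C[C@](C)(O[Si](C)(C)C)CC1 | intermediate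
9 | (6R)-2,3-dibromo-3,6-dimethyl-6-(trimethylsilyloxy)cycloheptan-1-one (dibromide diastereomers) | CC1(Br)C(Br)C(=O)C[C@](C)(O[Si](C)(C)C)CC1 | intermediate
10 | (R)-2-bromo-3,6-dimethyl-6-(trimethylsilyloxy)cyclohept-2-en-1-one | CC1=C(Br)C(=O)C[C@](C)(O[Si](C)(C)C)CC1 | intermediate
11 | (1R,6R)-2-bromo-3,6-dimethyl-6-(trimethylsilyloxy)cyclohept-2-en-1-ol | CC1=C(Br)[C@H](O)C[C@](C)(O[Si](C)(C)C)CC1 | intermediate
12 | (1R,6R)-2-bromo-3,6-dimethylcyclohept-2-ene-1,6-diol (cis diol) | CC1=C(Br)[C@H](O)C[C@](C)(O)CC1 | intermediate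
13 | (1R,6R)-2-bromo-3,6,8,8-tetramethyl-7,9-dioxabicyclo[4.3.1]dec-2-ene (acetonide of 12) | BrC1=C(C)CC[C@]2(C)C[C@H]1OC(C)(C)O2 | intermediate
14 | 3-(trimethylsilyl)prop-2-yn-1-ol | C[Si](C)(C)C#CCO | starting material
15 | (E)-3-(trimethylsilyl)prop-2-en-1-ol | C[Si](C)(C)/C=C/CO | intermediate
16 | (E)-3-(trimethylsilyl)prop-2-enal | C[Si](C)(C)/C=C/C=O | intermediate
17 | [(1R,6R)-3,6,8,8-tetramethyl-7,9-dioxabicyclo[4.3.1]dec-2-en-2-yl]lithium | [Li]C1=C(C)CC[C@]2(C)C[C@H]1OC(C)(C)O2 | intermediate
18 | (E)-1-[(1R,6R)-3,6,8,8-tetramethyl-7,9-dioxabicyclo[4.3.1]dec-2-en-2-yl]-3-(trimethylsilyl)prop-2-en-1-ol (carbinol epimers) | C[Si](C)(C)/C=C/C(O)C1=C(C)CC[C@]2(C)C[C@H]1OC(C)(C)O2 | intermediate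
19 | (E)-1-[(1R,6R)-3,6,8,8-tetramethyl-7,9-dioxabicyclo[4.3.1]dec-2-en-2-yl]-3-(trimethylsilyl)prop-2-en-1-one | C[Si](C)(C)/C=C/C(=O)C1=C(C)CC[C@]2(C)C[C@H]1OC(C)(C)O2 | intermediate
20 | dichloroiron dienolate of 21 (C4–O–FeCl2, C4=C5 and C2=C3; C1, C6, C8 as in 21) | Cl[Fe](Cl)OC1=C2[C@H]3C[C@@](C)(CC[C@@]2(C)C=C1)OC(C)(C)O3 | intermediate
21 | (3aS,4R,6R,8aS)-6,8a-dimethyl-4,6-(propane-2,2-diyldioxy)-4,5,6,7,8,8a-hexahydroazulen-3(3aH)-one (trans-fused) | O=C1C=C[C@]2(C)CC[C@]3(C)C[C@@H](OC(C)(C)O3)[C@@H]12 | intermediate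
22 | (3S,3aS,4R,6R,8aS)-6,8a-dimethyl-3-(propan-2-yl)-4,6-(propane-2,2-diyldioxy)-3,3a,4,5,6,7,8,8a-octahydroazulen-3-ol | CC(C)[C@]1(O)C=C[C@]2(C)CC[C@]3(C)C[C@@H](OC(C)(C)O3)[C@@H]12 | intermediate
23 | (3S,3aS,4R,6R,8aS)-6,8a-dimethyl-3-(propan-2-yl)-3,3a,4,5,6,7,8,8a-octahydroazulene-3,4,6-triol | CC(C)[C@]1(O)C=C[C@]2(C)CC[C@@](C)(O)C[C@@H](O)[C@@H]12 | intermediate
24 | vanillic acid (4-hydroxy-3-methoxybenzoic acid) | COc1cc(C(=O)O)ccc1O | starting material
25 | 4-acetoxy-3-methoxybenzoic acid | COc1cc(C(=O)O)ccc1OC(C)=O | intermediate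
26 | (3S,3aS,4S,6R,8aS)-3,6-dihydroxy-6,8a-dimethyl-3-(propan-2-yl)-3,3a,4,5,6,7,8,8a-octahydroazulen-4-yl 4-acetoxy-3-methoxybenzoate | CC(C)[C@]1(O)C=C[C@]2(C)CC[C@@](C)(O)C[C@H](OC(=O)c3ccc(OC(C)=O)c(OC)c3)[C@@H]12 | intermediate
27 | (3S,3aS,4S,6R,8aS)-3,6-dihydroxy-6,8a-dimethyl-3-(propan-2-yl)-3,3a,4,5,6,7,8,8a-octahydroazulen-4-yl 4-hydroxy-3-methoxybenzoate | COc1cc(C(=O)O[C@H]2C[C@](C)(O)CC[C@@]3(C)C=C[C@@](O)(C(C)C)[C@H]23)ccc1O | target

**Step count**

Total: 17 steps. Longest linear sequence: 14 steps (steps 1–7, 10–14, 16, 17); steps 8–9 and step 15 are side branches.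

**Steps most likely to fail**

1. Step 12. The Lewis acid may open or ionise the acetonide, closure at the fully substituted C1 may be slow, the dienolate may expel the C6 oxygen by β-elimination, or C5 may be protonated from the lower face to give the cis-fused ketone. Fallback, from 13 back to 21, builds the five-membered ring by conjugate addition and metathesis instead. Bromine–lithium exchange on 13 and formylation with N,N-dimethylformamide would give the unsaturated carbaldehyde F1. Copper-mediated 1,4-addition of vinylmagnesium bromide (CuBr·SMe2, Me3SiCl) should deliver vinyl to C1 from the face away from the dioxane bridge and give the silyl enol ether F2, whose mild hydrolysis gives the trans vinyl aldehyde F3. Addition of vinylmagnesium bromide gives the dienol F4, ring-closing metathesis with the second-generation Grubbs catalyst (H2IMes)(PCy3)Cl2Ru=CHPh closes C2=C3 to the cyclopentenol F5, and Dess–Martin oxidation returns to 21.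

2. Step 16. SN2 displacement at C6 may fail because the attack face carries the syn isopropyl group and the C8 methyl, leading to elimination or recovered alcohol. Fallback, from 23 back to 26, inverts C6 by oxidation and directed reduction. Dess–Martin oxidation of the only secondary hydroxyl gives the dihydroxy ketone F6. Evans–Saksena reduction with Me4NBH(OAc)3 in MeCN/AcOH delivers hydride from the two tertiary hydroxyls on the lower face and should give the C6-epimeric triol F7. Esterification of its secondary hydroxyl with acid 25 (N,N'-dicyclohexylcarbodiimide, 4-(dimethylamino)pyridine, CH2Cl2), with retention, gives 26.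

3. Step 14. The acid needed to cleave the acetonide may ionise the tertiary allylic C4 carbinol, leading to dehydration to a cyclopentadiene or allylic methanolysis. Fallback, from 21 back to 23, removes the acetal before the carbinol exists. Hydrolysis of 21 with aqueous AcOH gives the dihydroxy enone F8, and N-(trimethylsilyl)imidazole gives the bis(trimethylsilyl) ether F9. Isopropylcerium dichloride adds as in step 13, the lower face still carrying the methyl and the C6 silyloxy group, to give the carbinol F10. K2CO3 in MeOH removes both silyl groups without acid and gives 23.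

**Further compounds**

F1 | step 12 | (1R,6R)-3,6,8,8-tetramethyl-7,9-dioxabicyclo[4.3.1]dec-2-ene-2-carbaldehyde | O=CC1=C(C)CC[C@]2(C)C[C@H]1OC(C)(C)O2
F2 | step 12 | trimethylsilyl enol ether of F3 (C1 vinyl up, C4H=C5; C1, C6, C8 as in 21) | C=C[C@]1(C)CC[C@]2(C)C[C@@H](OC(C)(C)O2)C1=CO[Si](C)(C)C
F3 | step 12 | (1R,2S,3S,6R)-3-ethenyl-3,6,8,8-tetramethyl-7,9-dioxabicyclo[4.3.1]decane-2-carbaldehyde | C=C[C@]1(C)CC[C@]2(C)C[C@@H](OC(C)(C)O2)[C@H]1C=O
F4 | step 12 | 1-[3-ethenyl-3,6,8,8-tetramethyl-7,9-dioxabicyclo[4.3.1]decan-2-yl]prop-2-en-1-ol (ring centres as in F3, carbinol epimers) | C=C[C@]1(C)CC[C@]2(C)C[C@@H](OC(C)(C)O2)[C@H]1C(O)C=C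
F5 | step 12 | C4 alcohol corresponding to 21 (3-hydroxy in place of 3-oxo, carbinol epimers; other centres as in 21) | OC1C=C[C@]2(C)CC[C@]3(C)C[C@@H](OC(C)(C)O3)[C@@H]12
F6 | step 16 | 3,6-dihydroxy-6,8a-dimethyl-3-(propan-2-yl)-3a,5,6,7,8,8a-hexahydroazulen-4(3H)-one (C6 ketone of 23; other centres as in 23) | CC(C)[C@]1(O)C=C[C@]2(C)CC[C@@](C)(O)CC(=O)[C@@H]12
F7 | step 16 | (3S,3aS,4S,6R,8aS)-6,8a-dimethyl-3-(propan-2-yl)-3,3a,4,5,6,7,8,8a-octahydroazulene-3,4,6-triol | CC(C)[C@]1(O)C=C[C@]2(C)CC[C@@](C)(O)C[C@H](O)[C@@H]12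
F8 | step 14 | (3aS,4R,6R,8aS)-4,6-dihydroxy-6,8a-dimethyl-4,5,6,7,8,8a-hexahydroazulen-3(3aH)-one | O=C1C=C[C@]2(C)CC[C@@](C)(O)C[C@@H](O)[C@@H]12
F9 | step 14 | 4,6-bis(trimethylsilyl) ether of F8 | O=C1C=C[C@]2(C)CC[C@@](C)(O[Si](C)(C)C)C[C@@H](O[Si](C)(C)C)[C@@H]12
F10 | step 14 | 4,6-bis(trimethylsilyl) ether of 23 | CC(C)[C@]1(O)C=C[C@]2(C)CC[C@@](C)(O[Si](C)(C)C)C[C@@H](O[Si](C)(C)C)[C@@H]12
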